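The constants of this flask are unknown, so the meeting set out to read one constant from the theta run.

common to all: left-handed substrate 0.33 M; right-handed substrate 0.33 M; free catalyst 0.56 mM

| charge | partner | racemization catalyst | remark | time |
|---|---|---|---|---|
| theta | 0.99 M | 2.4 mM | run made earlier |  |
| flask | 0.990 M | 1.2 mM |  | 1.5 h |

- theta (time / min: left-handed substrate / %, left-handed product / %, right-handed substrate / %): 0.667: 28, 37, 34; 2.00: 22, 46, 28; 3.00: 23, 50, 22; 5.00: 23, 49, 24; 6.00: 24, 51, 20; 10.0: 24, 52, 24

(scatter of a reading: 1.5 percentage points)

- free catalyst is single-handed; left-handed substrate and right-handed substrate are mirror images of each other, charged as a racemate, each of them at the stated concentration
- the numbers in the tables scatter by 1.5 percentage points (one standard deviation)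
- the reaction counts as stopped when no species that holds the left-handed substrate and right-handed substrate together changes by six tenths of a point or more over the second half of the time
- no earlier run changes the charge of racemization catalyst; that part of a forecast is a guess

- the state of affairs at 1.5 h: stopped, and by what, or still going (forward and back rates have come level / no working catalyst is left / all of the left-handed substrate has reacted / it is still moving / the partner has run out first)
- conversion of left-handed substrate and right-handed substrate together at 1.5 h
- amount of left-handed product at 1.5 h, in percent of the left-handed substrate and right-handed substrate together charged
- amount of right-handed substrate at 1.5 h, in percent of the left-handed substrate and right-handed substrate together charged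

The chair read out the forecast: forward and back rates have come level, conversion 52% (48% to 55%), left-handed product 52% (47% to 55%), right-handed substrate 24% (22% to 26.5%). Its ground, in its own words: “A smooth approach to a plateau with equal enantiomers suggests equilibrium”.

A member objected that the theta run has no partner column. A flat line there cannot tell equilibrium from a partner that has gone. She proposed a side loss, first order in c_partner, beside the step to product. Both rates carry c_partner, so their comparison does not depend on it.

Suppose the racemization catalyst keeps the substrates level. Then the share of partner spent on substrate at any moment is c_substrates/(c_substrates + L). Summed over a run that spends its partner, charged partner equals substrate used plus L·ln(starting c_substrates/final c_substrates).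

In the last theta reading, c_substrates has gone from 0.660 M to 0.317 M. If the partner is taken as gone there, that reading gives 0.881 M for the loss level L, with the scatter of the readings in it. L is the substrate total at which, for this free catalyst charge, partner divides equally between product and loss. On this reckoning the share in the theta run drifts down, from 42.8% to 26.4%.

The chair noted that the flask has the theta charges of partner and free catalyst, and that its racemization catalyst stands at half the theta charge, a change no earlier run tests. The member then carried the last theta conversion over to the flask, 52.0%. Her figure and the forecast's come from the same theta readings, so their agreement is no check, but she named the partner as limiting reagent.

The state of the flask at the asked time: the partner has run out first. It gives conversion 51.2%, left-handed product 48.2%, right-handed substrate 24.4%. At 1.50 h it holds 0% of its partner, less than the 49% of its left-handed substrate. Put through the same balance, its conversion gives a loss level of 0.908 M, beside 0.881 M from the theta reading.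

    partner + free catalyst + left-handed substrate → free catalyst + left-handed product (k = 76.0 /M²/s)
    partner + free catalyst + right-handed substrate → free catalyst + right-handed product (k = 3.40 /M²/s)
    left-handed substrate + racemization catalyst ⇌ right-handed substrate + racemization catalyst, rate k3*[racemization catalyst]*[left-handed substrate] forward; the back reaction follows from the equilibrium constant (k = 12.0 /M/s)
    partner → decomposed reagent (k = 0.0170 /s)

A neighbour flask like this one, with 0.25 M of partner, has the same free catalyst charge, and L is carried over to it. Applied to that whole partner charge, the starting share gives 0.107 M of substrate used, and the share at the midway substrate level gives an estimated conversion of 15.4%. The computed neighbour flask gives 16.4%.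

The data come from a simulation for substances that don't exist.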